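The coupling partner is the species to watch. Nobody read it directly, so I reckoned it from the substrate.

the same everywhere: substrate 0.20 M
- Thursday's: coupling partner 0.16 M; initiator 1 mM; run made earlier
- Friday's: coupling partner 0.16 M; initiator 4 mM; run made earlier
- east: coupling partner 0.160 M; initiator 2.0 mM; time 6.0 d
- south-east: coupling partner 0.160 M; initiator 2.0 mM; time 8.0 d

| run | time / d | substrate / % | over-reaction product / % | target / % | isomer of the product / % |
|---|---|---|---|---|---|
| Thursday's | 0.333 | 90.9 | 2.3 | 5.9 | 1.0 |
| Thursday's | 0.833 | 80.9 | 10.0 | 7.7 | 0.8 |
| Thursday's | 1.67 | 75.8 | 20.0 | 3.6 | 0.8 |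
| Thursday's | 2.50 | 75.3 | 23.0 | 0.6 | 0 |
| Thursday's | 4.00 | 75.5 | 24.3 | 0.3 | 0 |
| Friday's | 0.625 | 69.7 | 13.6 | 14.8 | 0.9 |
| Friday's | 1.25 | 61.0 | 29.2 | 7.7 | 1.3 |
| Friday's | 2.00 | 60.9 | 36.2 | 2.1 | 0 |
| Friday's | 3.00 | 61.2 | 38.0 | 0.3 | 0.3 |
| Friday's | 4.00 | 60.4 | 39.1 | 0 | 0 |

(readings scatter by 0.3 percentage points)

- which of these there is most of at the end, counted by the substrate in it, east (target / isomer of the product / over-reaction product / substrate)
- which of these there is most of at the end, counted by the substrate in it, south-east (target / isomer of the product / over-reaction product / substrate)
- how much there is at the end of the one of these that leads, in percent of the substrate charged: east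
- how much there is at the end of the one of these that leads, in percent of the substrate charged: south-east

Thursday's substrate went flat by 2.50 d. I took one partner per substrate lost, so the flat part of Thursday's run gave coupled partner:

0.0492 M

Friday's run, from the same partner charge, gave:

0.0784 M

That is more than Thursday's figure, so Thursday's stop was not partner used up by coupling. I assumed the rest decayed by itself. I then froze one number for each run: partner coupled over partner decayed, taken over the whole run. It is an average at these partner and substrate charges, not a constant of the flask:

Thursday's: 0.444

Friday's: 0.961

The initiator of east lies at the geometric mean of those two runs, so I took the geometric mean of the ratios: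

0.653

This is the coupling ratio, partner coupled over partner decayed in a whole run at these charges. It gave substrate left:

68.4%

Both flasks run longer than Thursday's flat stretch took to begin, so I expected that figure in both.

The forecast gave 68% for east and 68% for south-east: “substrate leads”.

East ended at 67.9% substrate and south-east at 67.9%.

    substrate + initiating radical → capped initiator + first chain carrier (k = 45000 /M/s)
    2 first chain carrier → ended chains A (k = 9.00 × 10⁶ /M/s)
    coupling partner → decomposed reagent (k = 1.80 × 10⁻⁵ /s)
    2 second chain carrier → ended chains B (k = 8.00 × 10⁷ /M/s)
    first chain carrier → ended carrier (k = 0.480 /s)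
    target → over-reaction product (k = 2.40 × 10⁻⁵ /s)
    substrate + second chain carrier → released group + first chain carrier (k = 2000 /M/s)
    initiator → 2 initiating radical (k = 2.90 × 10⁻⁷ /s)
    target ⇌ isomer of the product (K = 0.150, k = 3.80 × 10⁻⁶ /s)
    coupling partner + first chain carrier → target + second chain carrier (k = 17000 /M/s)

The coupling partner, the limiting reagent, stood at 0% of its charge in east, with 68% of the substrate left. In south-east at 0.251 d, its half-life by coupling was 0.87 d and by decay 0.446 d, so decay ran faster. Released group over decomposed reagent in east came to 0.659, against my coupling ratio of 0.653. The neighbour like south-east but charged with 0.64 M of partner ended at a ratio of 0.211, and there over-reaction product led with 55.9%.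

The data were computed with made-up constants; the scatter is artificial.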